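Over the days of the runs, I asked first whether time still counted: free monomer in larch read 20.7% at 3.00 d and 20.7% at 8.00 d, and in alder 3.6% at 3.00 d and 3.7% at 4.00 d, differences inside the scatter of 0.5 percentage points, so I read both runs as stopped.

common to all: free monomer 10 mM

| charge | transfer agent | initiator | remark | time |
|---|---|---|---|---|
| alder | 3 mM | 1 mM | the very flask that is asked about, followed so far |  |
| larch | 3 mM | 0.50 mM | run made earlier |  |
| flask | 3.00 mM | 1.0 mM |  | 10 d |

- alder (time / d: monomer in chains / %, free monomer / %): 1.04: 91.5, 8.8; 2.08: 94.9, 4.9; 3.00: 96.3, 3.6; 4.00: 95.7, 3.7
- larch (time / d: monomer in chains / %, free monomer / %): 0.625: 61.7, 38.0; 1.25: 74.4, 25.8; 3.00: 78.2, 20.7; 8.00: 79.3, 20.7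

(standard deviation of a reading: 0.5 percentage points)

- average number of monomer units in a chain (chains begun, living or dead) at 10 d
- part of the free monomer that has reacted at 10 d

- the average divides the monomer in chains by the number of chains begun, living and dead together
- the earlier runs do not show the number of chains; that part of a forecast is a guess

Then I asked where they stopped. Counted in halvings of the free monomer fraction, larch had gone through 2.27 and alder 4.76, about twice as many on twice the initiator, so I took the stopping point to follow the initiator charge. I carried the halvings of free monomer per mM of initiator charged, read from alder as 4.76 /mM, and called it the stopping count. The flask asked about is alder itself, so my reckoning left 3.70% of the free monomer at 10 d, which means 96.3% reacted; the readings showed no chains to count.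

The forecast gave 96.4% reacted, between 95.8% and 97%, and a dp of 2.8, between 2.4 and 5, with the warning “Poor transfer would raise it.”

The flask gave 96.0% reacted, which is 4.66 halvings against my 4.76, and a dp of 9.76, above the top of the forecast's range.

    living end + transfer agent → dead chain (kL = 13.7 /M/h)
    initiator + monomer in chains → spent initiator B (k = 0.505 /M/h)
    living end → dead end A (k = 0.0424 /h)
    free monomer + living end → monomer in chains + living end, rate k4*[living end]*[free monomer] (k = 245 /M/h)
    free monomer + initiator → living end + monomer in chains (k = 37.9 /M/h)

At 10.0 d in the flask the half-life of free monomer by its passing into monomer in chains was 930 d, far longer than the 10 d of the run, with initiator down to 0.049% of its charge. In the same flask transfer agent kept 85% of its charge, 0.242 halvings against 4.66 for free monomer, and chains begun came to 0.982 of the initiator charge. For the neighbour charged with 1.7 mM of initiator, the stopping count gave 8.09 halvings, or 0.366% of free monomer, and that flask stood at 0.26%.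

(The runs stem from a simulated flask with constants of no real substance.)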